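The quinone ring (C1 carbonyl, C2–OH, C3–hexadecyl, C4 carbonyl, C5–OMe, C6–H), the only ring, is closed last by a Moore rearrangement. Heating a 4-hydroxy-4-(methoxyethynyl)cyclobutenone opens the four-membered ring to an enynylketene, which recloses by forming the C4–C5 bond; in one operation the two alkyne carbons are inserted as C5 and C6 between the future para carbonyls C1 and C4, at the quinone oxidation level. The step exploits the C6–H/C5–OMe pair flanked by both carbonyls: C6–H receives the carbinol hydrogen, C5–OMe is the ynol ether terminus. The precursor is assembled from di-tert-butyl squarate, 1-bromohexadecane and lithium methoxyacetylide; acid finally frees the C2 hydroxyl.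

Key step: step 3

Remark: the target is achiral; the carbinol stereocenter of 8 is formed racemic and is destroyed in step 3, so no stereocontrol is needed.

Step 1
Reactants: 1 di-tert-butyl squarate (3,4-di-tert-butoxycyclobut-3-ene-1,2-dione); 2 1-bromohexadecane
Product: 5 3-tert-butoxy-4-hexadecylcyclobut-3-ene-1,2-dione, via hexadecylmagnesium bromide 3 (not isolated), via magnesium alkoxide adduct 4 (not isolated)
Conditions: 2, Mg, THF, 23 to 50 °C; then 1, THF, −78 °C; (CF3CO)2O, −78 °C; H2O, −78 to 0 °C
Reagents that add atoms: water, O
Why: Grignard formation and 1,2-addition to one of the two equivalent squarate carbonyls, followed by trifluoroacetylation of the tertiary alkoxide, ionization to the tert-butoxy-stabilized cyclobutenyl cation and hydrolysis with loss of tert-butanol (the squarate addition/1,3-carbonyl transposition sequence), should give the monoalkyl dione, the cold aqueous quench sparing the remaining acid-labile tert-butyl vinylogous ester.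

Step 2
Reactants: 5 3-tert-butoxy-4-hexadecylcyclobut-3-ene-1,2-dione; 6 chloroacetaldehyde dimethyl acetal (2-chloro-1,1-dimethoxyethane)
Product: 8 racemic 3-tert-butoxy-2-hexadecyl-4-hydroxy-4-(methoxyethynyl)cyclobut-2-en-1-one, via lithium methoxyacetylide 7 (not isolated)
Conditions: 6, LiNEt2 (3.0 equiv, from Et2NH and n-BuLi), THF, 0 °C; then add to 5, THF, −78 °C; aq. NH4Cl, −78 °C
Reagents that add atoms: none
Why: Threefold action of LiNEt2 on 6 (loss of MeOH, loss of HCl, deprotonation) gives the lithium ynol ether acetylide 7, which should add 1,2 to the ketone-like C2 carbonyl of 5 and not to the C1 carbonyl, deactivated as a vinylogous ester by the tert-butoxy group, as is general for acetylide additions to 3-alkoxy-4-alkylcyclobutenediones; the carbinol stereocenter forms racemic and is erased in step 3.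

Step 3
Reactants: 8 racemic 3-tert-butoxy-2-hexadecyl-4-hydroxy-4-(methoxyethynyl)cyclobut-2-en-1-one
Product: 12 3-hexadecyl-2-hydroxy-5-methoxy-1,4-benzoquinone (target), via enynylketene 9 (not isolated), via aryl diradical 10 (not isolated), via tert-butoxyquinone 11 (not isolated)
Conditions: p-xylene (0.02 M, degassed), 138 °C; concentrate; CF3CO2H, CH2Cl2, 0 to 23 °C
Reagents that add atoms: none
Why: Heating opens the cyclobutenone by conrotatory 4π electrocyclic cleavage of the C(=O)–C(OH) σ bond, the hydroxyl rotating outward so that the methoxyethynyl group lies cis to the ketene in 9; the ketene carbon then bonds to the methoxy-bearing alkyne carbon (the C4–C5 bond of the quinone) to give the phenoxyl/aryl σ-diradical 10, and transfer of the hydroxyl hydrogen to the aryl radical carbon (the future C6–H) should deliver quinone 11 directly at the quinone oxidation level. The closest known reaction type is the Moore rearrangement of 4-alkynyl-4-hydroxycyclobutenones to 1,4-benzoquinones, which is established for tert-butoxy-substituted cyclobutenones and tolerates heteroatom-substituted alkyne termini. The six-membered ring closes in a 6-endo-dig mode at the alkyne (a cycloaromatization of the enynylketene), and it is the only ring of the skeleton. No stereocenter is formed and the racemic carbinol center of 8 is destroyed. The step needs 6-endo closure to win over 5-exo-dig closure to an alkylidenecyclopentenedione, a path favored when the alkyne terminus carries a radical-stabilizing aryl, silyl or ester group and not expected for a methoxy terminus, while the position of every substituent is fixed by the site of acetylide addition in step 2 and the methoxyalkyne lacks the β-hydrogen needed for retro-ene loss to a ketene. CF3CO2H then cleaves only the tert-butyl vinylogous ester of 11 by an E1 path, leaving the C5 methyl ether, and the acidic product should be separable from neutral by-products by NaHCO3 extraction.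

Compound list
1 | di-tert-butyl squarate (3,4-di-tert-butoxycyclobut-3-ene-1,2-dione) | CC(C)(C)OC1=C(OC(C)(C)C)C(=O)C1=O | starting material
2 | 1-bromohexadecane | CCCCCCCCCCCCCCCCBr | starting material
3 | hexadecylmagnesium bromide | CCCCCCCCCCCCCCCC[Mg]Br | intermediate
4 | bromomagnesium alkoxide of racemic 2,3-di-tert-butoxy-4-hexadecyl-4-hydroxycyclobut-2-en-1-one | CCCCCCCCCCCCCCCCC1(O[Mg]Br)C(OC(C)(C)C)=C(OC(C)(C)C)C1=O | intermediate
5 | 3-tert-butoxy-4-hexadecylcyclobut-3-ene-1,2-dione | CCCCCCCCCCCCCCCCC1=C(OC(C)(C)C)C(=O)C1=O | intermediate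
6 | chloroacetaldehyde dimethyl acetal (2-chloro-1,1-dimethoxyethane) | COC(CCl)OC | starting material
7 | lithium methoxyacetylide | COC#C[Li] | intermediate
8 | racemic 3-tert-butoxy-2-hexadecyl-4-hydroxy-4-(methoxyethynyl)cyclobut-2-en-1-one | CCCCCCCCCCCCCCCCC1=C(OC(C)(C)C)C(O)(C#COC)C1=O | intermediate
9 | (3Z)-3-tert-butoxy-2-hexadecyl-4-hydroxy-6-methoxyhexa-1,3-dien-5-yn-1-one (enynylketene, alkyne cis to the ketene) | CCCCCCCCCCCCCCCCC(=C=O)/C(OC(C)(C)C)=C(/O)C#COC | intermediate
10 | 3-tert-butoxy-2-hexadecyl-4-hydroxy-6-methoxyphenoxyl with a second radical center (σ aryl radical) at ring carbon C5 | CCCCCCCCCCCCCCCCC1=C(OC(C)(C)C)C(O)=[C]C(OC)=C1[O] | intermediate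
11 | 2-tert-butoxy-3-hexadecyl-5-methoxy-1,4-benzoquinone | CCCCCCCCCCCCCCCCC1=C(OC(C)(C)C)C(=O)C=C(OC)C1=O | intermediate
12 | 3-hexadecyl-2-hydroxy-5-methoxy-1,4-benzoquinone | CCCCCCCCCCCCCCCCC1=C(O)C(=O)C=C(OC)C1=O | target

Total step count: 3
Longest linear sequence: 3 steps (1 to 5 to 8 to 12)

Steps most likely to fail

Step 3. The enynylketene may close in the 5-exo-dig mode to an alkylidenecyclopentenedione, or the ynol ether may decompose thermally before the ring opens. The fallback sets out from 8 and comes back at 11. Semihydrogenation of the ynol ether (H2, Pd on CaCO3 poisoned with Pb(OAc)2, quinoline, EtOAc, 23 °C) should give racemic 3-tert-butoxy-2-hexadecyl-4-hydroxy-4-[(Z)-2-methoxyethenyl]cyclobut-2-en-1-one F1. Heating in toluene at 110 °C should bring about electrocyclic ring opening, 6π electrocyclization (the only closure open to an alkenyl group) and tautomerization to 2-tert-butoxy-3-hexadecyl-5-methoxybenzene-1,4-diol F2. Oxidation with Ag2O in Et2O at 23 °C should give 11, which CF3CO2H converts into 12 as in the second stage of step 3.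

Step 2. Diethylamine or methoxide left from the in-flask acetylide generation may attack the vinylogous ester of 5, and the ynol ether carbinol may rearrange under acid on work-up. The fallback sets out from 5 and comes back at 12. Commercial ethoxyacetylene is lithiated with n-BuLi (THF, −78 °C, no amine present) and added to 5 to give racemic 3-tert-butoxy-4-(ethoxyethynyl)-2-hexadecyl-4-hydroxycyclobut-2-en-1-one F3. Thermolysis (toluene, 100 °C) by the same ring expansion should give 2-tert-butoxy-5-ethoxy-3-hexadecyl-1,4-benzoquinone F4. MeOH with catalytic H2SO4 at 50 °C should then cleave the tert-butyl group and exchange the unhindered C5 vinylogous ethyl ester for the methyl ester by addition–elimination, the chain-flanked C2 hydroxyl staying free, to give 12.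

Step 1. The second tert-butyl group may be lost to the trifluoroacetic acid liberated during the carbonyl transposition, or the Grignard reagent may add twice. The fallback sets out from 3 and comes back at 5. Grignard reagent 3 is added to commercial diisopropyl squarate (THF, −78 °C; aq. NH4Cl) to give racemic 4-hexadecyl-4-hydroxy-2,3-di(propan-2-yloxy)cyclobut-2-en-1-one F5. Catalytic conc. HCl in CH2Cl2 at 23 °C should transpose it to the acid-stable 3-hexadecyl-4-(propan-2-yloxy)cyclobut-3-ene-1,2-dione F6. Hydrolysis (6 M HCl, THF, 50 °C) should give 3-hexadecyl-4-hydroxycyclobut-3-ene-1,2-dione F7. O-tert-butylation of this strong vinylogous acid with tert-butyl 2,2,2-trichloroacetimidate (CH2Cl2/cyclohexane, 23 °C) should give 5, both oxygen sites of the delocalized anion leading to the same ester.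

Further compounds
F1 | step 3 | racemic 3-tert-butoxy-2-hexadecyl-4-hydroxy-4-[(Z)-2-methoxyethenyl]cyclobut-2-en-1-one | CCCCCCCCCCCCCCCCC1=C(OC(C)(C)C)C(O)(/C=C\OC)C1=O
F2 | step 3 | 2-tert-butoxy-3-hexadecyl-5-methoxybenzene-1,4-diol | CCCCCCCCCCCCCCCCc1c(O)c(OC)cc(O)c1OC(C)(C)C
F3 | step 2 | racemic 3-tert-butoxy-4-(ethoxyethynyl)-2-hexadecyl-4-hydroxycyclobut-2-en-1-one | CCCCCCCCCCCCCCCCC1=C(OC(C)(C)C)C(O)(C#COCC)C1=O
F4 | step 2 | 2-tert-butoxy-5-ethoxy-3-hexadecyl-1,4-benzoquinone | CCCCCCCCCCCCCCCCC1=C(OC(C)(C)C)C(=O)C=C(OCC)C1=O
F5 | step 1 | racemic 4-hexadecyl-4-hydroxy-2,3-di(propan-2-yloxy)cyclobut-2-en-1-one | CCCCCCCCCCCCCCCCC1(O)C(OC(C)C)=C(OC(C)C)C1=O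
F6 | step 1 | 3-hexadecyl-4-(propan-2-yloxy)cyclobut-3-ene-1,2-dione | CCCCCCCCCCCCCCCCC1=C(OC(C)C)C(=O)C1=O
F7 | step 1 | 3-hexadecyl-4-hydroxycyclobut-3-ene-1,2-dione | CCCCCCCCCCCCCCCCC1=C(O)C(=O)C1=O
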